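the same everywhere: D 0.30 M

| flask | G | Q | remark | time |
|---|---|---|---|---|
| south | 1.3 equiv | 4 equiv | run made earlier |  |
| west | 1.3 equiv | 2 equiv | run made earlier |  |
| north-west | 1.3 equiv | 3 equiv | run made earlier |  |
| Saturday's | 1.30 equiv (fed, over 20.0 min) | 4.00 equiv | all but G at the start; G goes in evenly over 20.0 min, the run ends at 40 min | 40 min |
| Monday's | 1.30 equiv | 4.00 equiv (fed, over 20.0 min) | a stirred flask in which Q is dosed at a steady rate over 20.0 min without added volume, worked up at 40 min | 40 min |
| Thursday's | 1.30 equiv | 4.00 equiv | a closed flask charged with all of it at once and left for 40 min | 40 min |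
| Friday's | 1.30 equiv | 4.00 equiv | a single well-mixed tank run continuously and read at steady state, 40 min in it on average |  |

- south (time / min: L / %, E / %): 3.00: 95, 0; 8.00: 85, 9; 15.0: 70, 10; 25.0: 50, 20
- west (time / min: L / %, E / %): 2.50: 73, 2; 6.00: 86, 3; 15.0: 81, 8; 30.0: 66, 20
- north-west (time / min: L / %, E / %): 4.00: 92, 2; 12.0: 83, 12; 20.0: 70, 16; 30.0: 50, 23

(readings scatter by 2 percentage points)

- the stated concentrations are those of everything mixed, before any reaction; amounts are the same in each set-up
- the numbers in the tables scatter with a standard deviation of 2 percentage points
- reactions considered so far: D + Q -> L; Q + G -> X; L + X -> E; Q + E -> J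
- the feed brings no volume worth counting
- the earlier runs were made in a closed, stirred flask

- the set-up with the highest amount of L at the outlet or at the end, in percent of the D put in ("none" if the first two lie within 2 percentage points) (Saturday's / Monday's / Thursday's / Friday's / none)
- amount of L at the outlet or at the end, in percent of the D put in, Saturday's
- amount of L at the outlet or at the end, in percent of the D put in, Monday's
- amount of L at the outlet or at the end, in percent of the D put in, Thursday's
- amount of L at the outlet or at the end, in percent of the D put in, Friday's

Take the south run, whose charge is Thursday's, and count lifetimes of L. In the south flask L falls from 95% of the D charged at 3.00 min to 50% at 25.0 min. Treating that fall as pseudo-first-order gives 34.3 min as the lifetime of L, the time in which L drops to 36.8% of itself. The first reading comes far sooner than that, so I count D as L from the start.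

Thursday's flask ends 0.437 lifetimes after the last south reading, so I expect 32.3% of L. X needs both Q and G, and a dose fed evenly over 20.0 min arrives on average after 10.0 min, half the feed. So for Saturday's and Monday's flasks I start the clock that much later, which gives 43.2% for each. In Friday's tank, L leaves by outflow and by loss, so its share is one over one plus the ratio of the mean stay, 40 min, to the lifetime: 46.1%. Friday's then leads the fed flasks by 2.9 percentage points, against a margin of 2 points.

The weak link is the lifetime, whose stretch includes the first minutes. Reading it from 8.00 min on gives 32.0 min. Thursday's becomes 31.3% and Friday's 44.5%, with a lead of 1.7 points. I keep Friday's first, but that lead is thin.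

The forecast also names Friday's, with 41%, 43%, 32% and 46% in the order asked, and for the two fed flasks its ground is “Feeding G or Q delays X formation”. It separates the two fed flasks, and my reckoning does not.

The flasks give 43.9%, 44.7%, 31.7% and 48.6%, so Friday's is highest.

    D + Q → L (k = 0.0180 M⁻¹ s⁻¹)
    Q + G → X (k = 0.00150 M⁻¹ s⁻¹)
    L + X → E (k = 0.00350 M⁻¹ s⁻¹)
    Q + E → J (k = 0.00330 M⁻¹ s⁻¹)

Now read Thursday's flask later, at 1.5 h. That is 1.90 lifetimes past the last south reading, so the count gives 7.52% of L. The flask holds 9.12%.

The runs are calculated for an exercise; noise was put on by code.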